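The readings were computed on assumed constants; scatter was added.

**Moving charge.** Do not read the substrate peak against a full flask. Substrate is still going in, and each percentage counts the whole charge. Ask instead how much of what is fed turns into target.

| setting | north-east | north-west | flask |
|---|---|---|---|
| substrate | 0.010 M (fed, over 3.0 min) | 0.010 M (fed, over 3.0 min) | 0.010 M (fed, over 3.0 min) |
| free catalyst | 3.5 mol% | 5.5 mol% | 2.5 mol% |
| remark | run made earlier; the fed solution adds 0.20 times the starting volume | run made earlier; the fed solution adds 0.20 times the starting volume | the fed solution adds 0.20 times the starting volume |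
| time |  |  | 3.0 min |

- north-east (time / min: substrate / %, target / %): 0.667: 19.0, 4.2; 1.33: 34.5, 10.0; 2.00: 50.1, 16.1; 2.50: 62.2, 20.7; 3.00: 73.3, 25.5
- north-west (time / min: substrate / %, target / %): 0.250: 5.8, 0.3; 0.417: 11.3, 1.5; 0.833: 20.6, 5.8; 1.50: 36.6, 12.7; 3.00: 72.9, 27.5

(scatter of a reading: 0.5 percentage points)

1. amount of substrate in percent of the substrate charged, at 20 s, 1.0 min and 3.0 min

- charges are per starting volume, the dose included; the dosed solution carries all of it
- percentages count the whole charge, also what has not yet gone in

**Drain share.** Late in the dose, the north-east readings show target gained at 28.2% of the substrate fed. Call this ratio, target gained over substrate fed in the same stretch, the drain share. Substrate is then what was fed, less the drain share of what was fed after a lag. The lag is the time at which the late target line meets zero.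

**Turn the loading.** By hand, going from 3.5 mol% to 5.5 mol% multiplies the drain share by 1.57, if target follows catalyst. Over its own late stretch, the north-west run reads 29.6%, which is 1.05 times the north-east reading. Extend that line down to 2.5 mol%. For this flask I get 27.5%.

**Turn the clock.** By hand, the flask has received 11.1% at 20 s, 33.3% at 1.0 min and 100% at 3.0 min. The north-east lag reads 0.287 min; keep it for this flask. Subtracting the drain then gives me 10.7%, 26.8% and 75.1%.

**The forecast.** It says 10.6%, 27% and 76.5%, holding that “it barely depends on catalyst loading”. My end value lies lower than its end value.

**The flask.** It gives 9.86%, 27.1% and 76.0%, and the forecast held.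

    substrate + free catalyst ⇌ catalyst intermediate A (K = 51.0 L mol⁻¹, k = 95.4 L mol⁻¹ s⁻¹)
    catalyst intermediate A → catalyst intermediate B (k = 8.02 s⁻¹)
    catalyst intermediate B → free catalyst + target (k = 0.953 s⁻¹)
    2 free catalyst → spent catalyst (k = 81.1 L mol⁻¹ s⁻¹)
    target → over-reaction product (k = 3.12 × 10⁻⁵ s⁻¹)

**Feed against drain.** Between 1.50 min and 3.00 min, this flask shows a drain share of 26.9%, beside the 27.5% I carried and the 29.6% read in the north-west run, while substrate climbs from 39.5% to 76.0%, the accumulation of a semi-batch dose. At 3.00 min, with spent catalyst at 80.4% of the catalyst charged, the two catalyst intermediates of this flask hold 0.179% of the substrate charged, less than the 0.5 percentage points scatter of the earlier readings.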